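## Structural features

The target is a trans-fused decalin. Ring A is C1–C5 and C10, ring B is C5–C10, and C9 carries an (E)-3-methylpent-2-enoic acid chain (C11–C16). C17 is the methyl on C8, C18 and C19 are the equatorial methyl and the axial formyl carbon on C4, and C20 is the angular methyl on C10. There are five stereocentres, (3S,4S,5S,9R,10S). C3, C4, C5 and C10 are contiguous and C9 adjoins C10. C4 and C10 are both quaternary, with C19 and C20 syn-diaxial. Ring A carries an axial acetate at C3 next to C4, and ring B a trisubstituted C7=C8 alkene. The fragile groups are the aldehyde (nucleophiles, ylides, boranes), the acetate (strong bases and nucleophiles; once removed, the β-hydroxy aldehyde could undergo retro-aldol cleavage), the C7=C8 alkene (acid-induced migration) and the E geometry at C13=C14. The real difficulty is the quaternary C4: its two one-carbon groups must be placed correctly, next to an oxygenated C3 and in a ring that already holds the quaternary C10. The second problem is C9, whose chain must end equatorial. The key step exploits the O–C3–C4–C19 array of ring A: an oxygen-bearing C3 bonded to a quaternary C4 with a one-carbon arm is what an acyl anion at C3 leaves after adding to a C4=C19 acceptor. Ring B (C8 methyl, C7=C8, C5 bearing C4) is the carvone skeleton, whose isopropenyl group supplies C4, C18 and C19.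

## Logic of the disconnections

**29 ⇒ 28 ⇒ 27 (C19 oxidation level, protecting groups).** No skeletal bond is cut. The C19=O of 29 is taken back to C19–OH in 28, and the acid and hydroxyl of 28 to the tert-butyl ester and silyl ether of 27. The aldehyde cannot pass the ylide and borane steps, so it is made last. The forward oxidation must spare acetate, acid and both alkenes. The acetate must not shift to O19 during acidolysis; it cannot, because O3 and C19 are locked anti (trans-diaxial).

**27 ⇒ 23 + 25, and 25 ⇒ 24 (C12–C13).** The cut lies between sp3 C12 and sp2 C13. The E geometry then comes with fragment 25, and the bond is made by a B-alkyl cross-coupling. This avoids substitution at C11, which is hindered and prone to elimination toward the conjugated diene. The side chain shrinks to a vinyl group on C9. The forward step needs hydroboration at the terminal alkene only, coupling with retention, and an E-selective preparation of 25 from 24.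

**23 ⇒ 22 ⇒ 21 ⇒ 19 (C11=C12, then C9–H and C11–O).** C11=C12 is cut to the aldehyde 22. The C11–O and C9–H bonds of 21 are traced to the exocyclic C9=C11 alkene of 19. A planar C9 lets a bulky borane choose the face opposite C20, so the C9 stereocentre disappears from the problem. The forward steps need regio- and face-selective hydroboration, and oxidation and methylenation of the enolizable aldehyde 22 without enolization.

**19 ⇒ 18 ⇒ 17 (acetyl C–O, C9=C11).** The acetate is removed and C9=C11 is cut to the C9 ketone of 17, which is the carvone carbonyl. The forward methylenation must succeed on a ketone flanked by a quaternary carbon. The acetate is put on only afterwards because it would not survive the ylide.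

**17 ⇒ 16 ⇒ 14 ⇒ 12 (ring A redox).** No skeletal bond is cut: the O–Si bond, the C3–H and C19–H bonds, and C19=O from C19–NO2. A hydride bulky enough to give the axial C3 alcohol would also attack the C9 enone in conjugate fashion. The nitromethyl group is therefore converted first, and the resulting C19 hydroxyl on the axial arm delivers hydride to C3 from its own face while the enone is left alone. The aldehyde lives only between two steps and never meets the C9 methylenation. The forward steps need a Nef reaction that does not cleave the β-keto aldehyde, and an internal hydride transfer through a boat-like array.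

**12 ⇒ 11 (C3–C4, key step).** Cutting C3–C4 opens ring A and removes the C4 stereocentre. It leaves an aldehyde at C3 and a nitroalkene C4=C19 on a cyclohexenone whose two stereocentres are already set. The forward step needs umpolung of the aldehyde, 6-exo addition to a β,β-disubstituted acceptor, and the correct face at C4.

**11 ⇒ 10 ⇒ 9 (C19–N, C3 oxidation level).** The nitro group is placed directly on the terminal carbon of the isopropenyl group. C4 is never a ketone, so C5 is never α to a carbonyl and no Henry reaction has to be run beside an enone. The forward nitration must be regio- and E-selective and must spare the enone alkene.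

**9 ⇒ 7 ⇒ 4 + 5 ⇒ 1 + 2 (C3–O, C10–C1, C10–C20).** C10 is the α′ carbon of 1. Methylation first and allylation second puts the three-carbon chain anti to the isopropenyl group, which is the future trans ring fusion. Allyl bromide is reactive enough for the hindered enolate, and its alkene is carried to the C3 oxygen by hydroboration. The forward steps need kinetic α′ enolization and a borane that prefers the monosubstituted alkene over the isopropenyl group and the enone.

## Other disconnections considered

**Alternative 1:** The cut is C9–C11, with a temporary C8–C11 bond. In the forward step the C7 hydroxyl of allylic alcohol A2 directs the zinc carbenoid from Et2Zn and CH2I2 to the C8=C9 alkene, giving cyclopropyl carbinol A1. A cyclopropylcarbinyl-to-homoallyl opening would then release C11 as an electrophile and leave the C7=C8 alkene.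
- In favour: hydroxyl-directed cyclopropanation is among the most dependable stereospecific reactions. C9 is set by a directing group, not by steric approach, and one strain-release step gives both the C11 handle and the alkene position. On C9 control and on precedent it is the equal or the better of the hydroboration used here.
- Against: it assumes ring A is complete and so does nothing for C4. It needs an oxygen at C7 of defined configuration, to be introduced and then lost. The ring opening must cleave C8–C11 and not C8–C9. The C11 electrophile that results is hindered for substitution.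
- Comparison: the chosen plan solves C4 and the C3 oxygen in one C–C bond formation, which this route leaves open. Step economy should be similar or slightly worse because of the C7 redox detour.

**Alternative 2:** The cuts are C1–C10 and C4–C5. A chiral cationic oxazaborolidine Lewis acid would unite silyloxy dienoate A4 with enal A5 to give ring A aldehyde ester A3.
- In favour: it is convergent, forms two skeletal bonds and sets C5 and C10 together, with the absolute configuration from a catalyst. The silyloxy group and the formyl group are matched in regiochemistry. C4 would later be set by methylating the β-keto ester anti to C20, a reaction type with better precedent than the key step chosen here. On bond-forming efficiency and on C4 precedent this route is the better one.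
- Against: a β-alkyl-α-methyl enal is a sluggish dienophile and the diene is a push–pull system, so the cycloaddition is demanding. Ring B must still be closed, the C7 carbonyl removed, and C9 and the whole side chain built. The C3 ketone has to be reduced to the axial alcohol as here.
- Comparison: the two plans are about equal in steps to a decalin, but this one has more work afterwards, whereas ring B comes from the chiral pool in the chosen plan.

**Alternative 3:** The cut is C9–C10. A chiral iridium catalyst, for example from [Ir(cod)Cl]2 and a phosphoramidite, would ionize the dienyl carbonate of salicylate A7. The para carbon of the phenol attacks the substituted allyl terminus and closes ring B, giving dienone ester A6 with the C9 vinyl group cis to the C10 methyl.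
- In favour: C9 and C10 are set in one catalytic enantioselective step from a flat precursor, two stereocentres against one for the key step here. The vinyl group on C9 is the very handle that the chosen route reaches only after four steps (steps 10, 12, 13 and 14). The salicylate already provides C19 and the C3 oxygen. On stereocentres per step, on side-chain economy and on precedent of the reaction class it is the equal or the better.
- Against: C3, C4 and C5 remain to be set on a cross-conjugated dienone. This needs reduction of C1=C2 and C4=C5 with control of the trans ring fusion, beside C7=C8 and the vinyl group, followed by methylation at C4. Attack at the ortho carbon or at oxygen must also be suppressed.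
- Comparison: it is shorter on paper, but it trades the safe chiral-pool C5/C10 pair of the chosen plan for chemoselective reductions of uncertain outcome.

Key step: step 6

Remark on stereodescriptors: locants are those defined under "Structural features". Descriptors change between intermediates only where substituent priorities change; the spatial arrangement at C5 is that of (S)-carvone throughout.
Remark on the catalyst of step 6: both antipodes of the triazolium salt can be bought. The one that reinforces the substrate's own preference at C4 is to be identified by a trial run with each.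
Abbreviations: Sia2BH is bis(3-methylbutan-2-yl)borane; TBS is tert-butyldimethylsilyl; t-AmOH is 2-methylbutan-2-ol.

## Steps

Step 1
Reactants: 1 (S)-carvone; 2 iodomethane
Product: 4 (5S,6RS)-2,6-dimethyl-5-(prop-1-en-2-yl)cyclohex-2-en-1-one (6-methylcarvone; both C6 epimers), via lithium dienolate 3 (not isolated)
Conditions: LiN(i-Pr)2, THF, −78 °C; MeI, −78 → 0 °C
Reagents that add atoms: iodomethane, CI
Why: Kinetic α′-deprotonation of the enone gives the cross-conjugated dienolate, which is C-methylated (enolate alkylation); the new centre is epimeric but becomes planar again in step 2.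

Step 2
Reactants: 4 6-methylcarvone; 5 allyl bromide
Product: 7 (5R,6R)-2,6-dimethyl-5-(prop-1-en-2-yl)-6-(prop-2-en-1-yl)cyclohex-2-en-1-one (allyl trans to isopropenyl), via lithium enolate 6 (not isolated)
Conditions: LiN(i-Pr)2, THF, −78 → −20 °C; allyl bromide, DMPU, −78 → 0 °C
Reagents that add atoms: allyl bromide, C=CCBr
Why: Enolate alkylation with a reactive allylic halide; the electrophile approaches the planar enolate anti to the neighbouring isopropenyl group, so the chain ends trans to it and the methyl cis, which fixes C10 and the later trans ring fusion.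

Step 3
Reactants: 7 allylated enone
Product: 9 (5R,6R)-6-(3-hydroxypropyl)-2,6-dimethyl-5-(prop-1-en-2-yl)cyclohex-2-en-1-one, via trialkylborane 8 (not isolated)
Conditions: Sia2BH (from BH3·SMe2 and 2-methylbut-2-ene, 1.2 equiv), THF, 0 °C; then Me3NO·2H2O, 65 °C
Reagents that add atoms: trimethylamine N-oxide, C[N+](C)(C)[O-]
Why: Hydroboration–oxidation; the bulky dialkylborane should add to the monosubstituted allyl alkene much faster than to the hindered isopropenyl group or the conjugated ketone, with boron on the terminal carbon. The amine oxide oxidizes C–B without the Weitz–Scheffer epoxidation that alkaline peroxide would cause at the enone.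

Step 4
Reactants: 9 hydroxy enone
Product: 10 (5R,6R)-6-(3-hydroxypropyl)-2,6-dimethyl-5-[(E)-1-nitroprop-1-en-2-yl]cyclohex-2-en-1-one
Conditions: AgNO2 (3 equiv), TEMPO (0.4 equiv), 4 Å MS, ClCH2CH2Cl, 70 °C
Reagents that add atoms: silver nitrite, [Ag+].[O-]N=O
Why: Radical nitration of an alkene: NO2 from AgNO2 adds to the terminal carbon of the electron-rich isopropenyl group, TEMPO traps the tertiary radical, and loss of the hydroxylamine toward the acidic nitromethylene gives the conjugated (E)-nitroalkene with the nitro group anti to the ring. The electron-poor enone alkene should not compete, and any oxidation of the primary alcohol under these conditions converges on step 5.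

Step 5
Reactants: 10 nitroalkene alcohol
Product: 11 3-{(1R,6R)-1,3-dimethyl-6-[(E)-1-nitroprop-1-en-2-yl]-2-oxocyclohex-3-en-1-yl}propanal
Conditions: Dess–Martin periodinane, NaHCO3, CH2Cl2, 0 °C → rt
Reagents that add atoms: none
Why: Dess–Martin oxidation of the primary alcohol under buffered, non-basic conditions, so that the base-sensitive nitroalkene and the allylic C5 centre are not disturbed.

Step 6
Reactants: 11 aldehyde nitroalkene
Product: 12 (4aS,5R,8aR)-2,5,8a-trimethyl-5-(nitromethyl)-4a,7,8,8a-tetrahydronaphthalene-1,6(4H,5H)-dione (3,9-diketone; C18 methyl equatorial and C19 nitromethyl axial on C4)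
Conditions: (5aR,10bS)- or (5aS,10bR)-2-(pentafluorophenyl)-5a,10b-dihydro-4H,6H-indeno[2,1-b][1,2,4]triazolo[4,3-d][1,4]oxazin-2-ium tetrafluoroborate (matched antipode, 20 mol %), NaOAc (40 mol %), t-AmOH, 0 °C → rt
Reagents that add atoms: none
Why: Proposed new method: the carbene freed from the triazolium salt by acetate adds to the C3 aldehyde and proton transfer gives the acyl-anion equivalent (Breslow intermediate), which adds to C4, the β-carbon of the nitroalkene; protonation of the nitronate at C19 and loss of the carbene leave the C3 ketone, the closest known reaction type being the carbene-catalysed intramolecular Stetter cyclization onto enoates and enones that builds quaternary centres in five-membered and aryl-fused rings, together with intermolecular Stetter additions of aliphatic aldehydes to nitroalkenes. Ring A closes in the 6-exo-trig mode through a chair in which the C1–C2 tether and C4 are both equatorial on ring B, so the ring fusion set in step 2 is not at risk. The only new stereocentre is C4: in that chair the trigonal C19, whose inward substituent is a hydrogen, is expected to take the axial site syn to C20 in preference to the C18 methyl, and the matched antipode of the catalyst should reinforce attack on that face. The step needs chemoselectivity for the nitroalkene over the hindered conjugated C9 ketone (crossed benzoin) and over aldol reactions at C2; the high electrophilicity of the nitroalkene, the irreversibility of the conjugate addition and the weak acetate base should secure it. The weak base should also limit deconjugation of the nitroalkene and epimerization at allylic C5.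

Step 7
Reactants: 12 nitromethyl diketone
Product: 14 (1R,4aR,8aS)-1,4a,6-trimethyl-2,5-dioxo-1,2,3,4,4a,5,8,8a-octahydronaphthalene-1-carbaldehyde (3,9-dioxo C19 aldehyde), via sodium nitronate 13 (not isolated)
Conditions: NaOMe, MeOH, 0 °C; then aq. TiCl3, NH4OAc (pH 5–6), THF, 0 °C → rt
Reagents that add atoms: water, O
Why: Nef reaction in its reductive form: trivalent titanium reduces the nitronate through the oxime to the imine, which hydrolyses at buffered pH to the aldehyde, while ketones and the alkene are not affected. The non-enolizable β-keto aldehyde is taken on at once.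

Step 8
Reactants: 14 keto aldehyde
Product: 16 (4aR,5R,6S,8aR)-6-hydroxy-5-(hydroxymethyl)-2,5,8a-trimethyl-4a,5,6,7,8,8a-hexahydronaphthalen-1(4H)-one (3,19-diol; C3 hydroxyl axial and anti to C19), via hydroxy diketone 15 (not isolated)
Conditions: Me4NBH(OAc)3 (6 equiv), MeCN/AcOH (1:1), −20 °C → rt
Reagents that add atoms: none
Why: Triacetoxyborohydride reduces the aldehyde but not an undirected ketone. The C19 alkoxyborohydride so formed can reach only the face of C3 on which the axial C19 arm stands (Evans–Saksena directed reduction), so hydride enters there and the C3 hydroxyl becomes axial, trans to C19. The conjugated C9 ketone has no directing group and should stay.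

Step 9
Reactants: 16 diol
Product: 17 (4aR,5R,6S,8aR)-5-{[tert-butyl(dimethyl)silyl]oxymethyl}-6-hydroxy-2,5,8a-trimethyl-4a,5,6,7,8,8a-hexahydronaphthalen-1(4H)-one
Conditions: TBSCl (1.1 equiv), imidazole, DMF, 0 °C → rt
Reagents that add atoms: tert-butyldimethylsilyl chloride, CC(C)(C)[Si](C)(C)Cl
Why: Silylation selective for the primary hydroxyl over the axial secondary hydroxyl, which is flanked by the quaternary C4.

Step 10
Reactants: 17 silyl ether enone
Product: 18 (1R,2S,4aR,8aS)-1-{[tert-butyl(dimethyl)silyl]oxymethyl}-1,4a,6-trimethyl-5-methylidene-1,2,3,4,4a,5,8,8a-octahydronaphthalen-2-ol (C9=C11 exocyclic; C7=C8 retained)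
Conditions: Ph3PCH3Br (4 equiv), KOt-Bu (3.8 equiv), toluene, 90 °C
Reagents that add atoms: methylenetriphenylphosphorane (from methyltriphenylphosphonium bromide), C=P(c1ccccc1)(c1ccccc1)c1ccccc1
Why: Wittig methylenation of the only carbonyl group with excess ylide at elevated temperature, as used for hindered ketones. The first equivalent only deprotonates the C3 hydroxyl, and the silyl group cannot migrate because O3 and C19 are anti.

Step 11
Reactants: 18 diene alcohol
Product: 19 (1R,2S,4aR,8aS)-1-{[tert-butyl(dimethyl)silyl]oxymethyl}-1,4a,6-trimethyl-5-methylidene-1,2,3,4,4a,5,8,8a-octahydronaphthalen-2-yl acetate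
Conditions: Ac2O, DMAP, pyridine, CH2Cl2, rt → 40 °C
Reagents that add atoms: acetic anhydride, CC(=O)OC(C)=O
Why: DMAP-catalysed acylation of the hindered axial alcohol. It is placed after the ylide step, which the acetate would not survive, and before steps that it tolerates.

Step 12
Reactants: 19 diene acetate
Product: 21 C11 primary alcohol (3-acetoxy; 19-OTBS; C7=C8; C9–CH2OH; 3S,4R,5S,9R,10R), via B-alkyl-9-BBN adduct 20 (not isolated)
Conditions: 9-BBN, THF, 0 → 50 °C; then NaBO3·4H2O, H2O, rt
Reagents that add atoms: sodium perborate, [Na+].[Na+].O[B-]1(O)OO[B-](O)(O)OO1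
Why: Hydroboration–oxidation: 9-BBN places boron on the terminal C11 of the diene and approaches from the face opposite the axial C20, so hydrogen enters C9 anti to C20 and C11 becomes equatorial, which sets C9. The trisubstituted C7=C8 and the acetate are inert, and perborate is mild enough for the acetate.

Step 13
Reactants: 21 C11 alcohol
Product: 22 C11 aldehyde (3-acetoxy; 19-OTBS; C7=C8; C9–CHO; 3S,4R,5S,9R,10R)
Conditions: Dess–Martin periodinane, NaHCO3, CH2Cl2, 0 °C
Reagents that add atoms: none
Why: Dess–Martin oxidation under buffered conditions, so that the β,γ-unsaturated aldehyde is formed without enolization toward C8=C9; it is used directly.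

Step 14
Reactants: 22 C11 aldehyde
Product: 23 C9 vinyl compound (3-acetoxy; 19-OTBS; C7=C8; C9–CH=CH2; 3S,4R,5S,9R,10R)
Conditions: Zn, CH2I2, Ti(Oi-Pr)4, THF, 0 °C → rt
Reagents that add atoms: diiodomethane, ICI
Why: Takai–Lombardo-type methylenation; the zinc–titanium methylene reagent is non-basic and selective for aldehydes, so C9 and the position of C7=C8 should be kept and the acetate left untouched.

Step 15
Reactants: 24 tert-butyl acetoacetate
Product: 25 tert-butyl (E)-3-{[(trifluoromethyl)sulfonyl]oxy}but-2-enoate
Conditions: Tf2O, aq. Me4NOH, hexanes, 5 °C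
Reagents that add atoms: trifluoromethanesulfonic anhydride, O=S(=O)(OS(=O)(=O)C(F)(F)F)C(F)(F)F
Why: O-sulfonylation of the β-keto ester enolate; with the non-coordinating tetramethylammonium counter-ion the unchelated enolate reacts, which gives the enol triflate with the triflate trans to the ester.

Step 16
Reactants: 23 C9 vinyl compound; 25 enol triflate
Product: 27 tert-butyl ester of the (13E)-enoate (3-acetoxy; 19-OTBS; 3S,4R,5S,9R,10S), via B-alkyl-9-BBN adduct 26 (not isolated)
Conditions: 9-BBN, THF, rt; then 25, Pd(dppf)Cl2 (5 mol %), aq. K3PO4, DMF, rt → 40 °C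
Reagents that add atoms: tert-butyl (E)-3-{[(trifluoromethyl)sulfonyl]oxy}but-2-enoate (25), C/C(OS(=O)(=O)C(F)(F)F)=C\C(=O)OC(C)(C)C
Why: 9-BBN adds to the monosubstituted vinyl group only, with boron on C12. The B-alkyl Suzuki–Miyaura coupling forms C12–C13 with retention at the sp2 carbon, so the chain ends trans to the ester (13E).

Step 17
Reactants: 27 protected ester
Product: 28 (E)-5-[(1R,4aS,5R,6S,8aS)-6-acetoxy-5-(hydroxymethyl)-2,5,8a-trimethyl-1,4,4a,5,6,7,8,8a-octahydronaphthalen-1-yl]-3-methylpent-2-enoic acid
Conditions: TFA/CH2Cl2/H2O (10:10:1), 0 °C → rt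
Reagents that add atoms: none
Why: Acidolysis removes the silyl ether by hydrolysis and the tert-butyl ester by loss of isobutene in one operation. The acetate survives and cannot shift to O19, because O3 and C19 are held anti in the rigid ring.

Step 18
Reactants: 28 hydroxy acid
Product: 29 (E)-5-[(1R,4aS,5S,6S,8aS)-6-acetoxy-5-formyl-2,5,8a-trimethyl-1,4,4a,5,6,7,8,8a-octahydronaphthalen-1-yl]-3-methylpent-2-enoic acid (target CNP0312710.1)
Conditions: Dess–Martin periodinane, CH2Cl2, 0 °C → rt
Reagents that add atoms: none
Why: Dess–Martin oxidation of the neopentyl primary alcohol, which tolerates the free acid, the acetate and both alkenes. The aldehyde has no α-hydrogen, so neither epimerization nor loss of acetate by elimination is possible.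

## Compound list

1 | (S)-carvone, (5S)-2-methyl-5-(prop-1-en-2-yl)cyclohex-2-en-1-one | CC1=CC[C@@H](CC1=O)C(C)=C | starting material
2 | iodomethane | CI | starting material
3 | lithium dienolate of 1 (O–Li on C9; C9=C10 and C7=C8) | CC1=CC[C@@H](C=C1[O-])C(C)=C.[Li+] | intermediate
4 | (5S,6RS)-2,6-dimethyl-5-(prop-1-en-2-yl)cyclohex-2-en-1-one | CC1=CC[C@@H](C(C)C1=O)C(C)=C | intermediate
5 | allyl bromide, 3-bromoprop-1-ene | C=CCBr | starting material
6 | lithium enolate of 4 | CC1=CC[C@@H](C(C)=C1[O-])C(C)=C.[Li+] | intermediate
7 | (5R,6R)-2,6-dimethyl-5-(prop-1-en-2-yl)-6-(prop-2-en-1-yl)cyclohex-2-en-1-one | C=CC[C@@]1(C)C(=O)C(C)=CC[C@@H]1C(C)=C | intermediate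
8 | bis(3-methylbutan-2-yl){3-[(1R,6R)-1,3-dimethyl-2-oxo-6-(prop-1-en-2-yl)cyclohex-3-en-1-yl]propyl}borane | CC(C)C(C)B(CCC[C@@]1(C)C(=O)C(C)=CC[C@@H]1C(C)=C)C(C)C(C)C | intermediate
9 | (5R,6R)-6-(3-hydroxypropyl)-2,6-dimethyl-5-(prop-1-en-2-yl)cyclohex-2-en-1-one | OCCC[C@@]1(C)C(=O)C(C)=CC[C@@H]1C(C)=C | intermediate
10 | (5R,6R)-6-(3-hydroxypropyl)-2,6-dimethyl-5-[(E)-1-nitroprop-1-en-2-yl]cyclohex-2-en-1-one | OCCC[C@@]1(C)C(=O)C(C)=CC[C@@H]1/C(C)=C/[N+](=O)[O-] | intermediate
11 | 3-{(1R,6R)-1,3-dimethyl-6-[(E)-1-nitroprop-1-en-2-yl]-2-oxocyclohex-3-en-1-yl}propanal | O=CCC[C@@]1(C)C(=O)C(C)=CC[C@@H]1/C(C)=C/[N+](=O)[O-] | intermediate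
12 | (4aS,5R,8aR)-2,5,8a-trimethyl-5-(nitromethyl)-4a,7,8,8a-tetrahydronaphthalene-1,6(4H,5H)-dione | O=C1CC[C@@]2(C)C(=O)C(C)=CC[C@@H]2[C@]1(C)C[N+](=O)[O-] | intermediate
13 | sodium nitronate of 12 | O=C1CC[C@@]2(C)C(=O)C(C)=CC[C@@H]2[C@]1(C)C=[N+]([O-])[O-].[Na+] | intermediate
14 | (1R,4aR,8aS)-1,4a,6-trimethyl-2,5-dioxo-1,2,3,4,4a,5,8,8a-octahydronaphthalene-1-carbaldehyde | O=C1CC[C@@]2(C)C(=O)C(C)=CC[C@@H]2[C@]1(C)C=O | intermediate
15 | (4aS,5R,8aR)-5-(hydroxymethyl)-2,5,8a-trimethyl-4a,7,8,8a-tetrahydronaphthalene-1,6(4H,5H)-dione | O=C1CC[C@@]2(C)C(=O)C(C)=CC[C@@H]2[C@]1(C)CO | intermediate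
16 | (4aR,5R,6S,8aR)-6-hydroxy-5-(hydroxymethyl)-2,5,8a-trimethyl-4a,5,6,7,8,8a-hexahydronaphthalen-1(4H)-one | O[C@H]1CC[C@@]2(C)C(=O)C(C)=CC[C@@H]2[C@]1(C)CO | intermediate
17 | (4aR,5R,6S,8aR)-5-{[tert-butyl(dimethyl)silyl]oxymethyl}-6-hydroxy-2,5,8a-trimethyl-4a,5,6,7,8,8a-hexahydronaphthalen-1(4H)-one | O[C@H]1CC[C@@]2(C)C(=O)C(C)=CC[C@@H]2[C@]1(C)CO[Si](C)(C)C(C)(C)C | intermediate
18 | (1R,2S,4aR,8aS)-1-{[tert-butyl(dimethyl)silyl]oxymethyl}-1,4a,6-trimethyl-5-methylidene-1,2,3,4,4a,5,8,8a-octahydronaphthalen-2-ol | O[C@H]1CC[C@@]2(C)C(=C)C(C)=CC[C@@H]2[C@]1(C)CO[Si](C)(C)C(C)(C)C | intermediate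
19 | acetate of 18 (3S,4R,5S,10R) | CC(=O)O[C@H]1CC[C@@]2(C)C(=C)C(C)=CC[C@@H]2[C@]1(C)CO[Si](C)(C)C(C)(C)C | intermediate
20 | C11 B-alkyl-9-borabicyclo[3.3.1]nonane adduct of 19 (3S,4R,5S,9R,10S) | CC(=O)O[C@H]1CC[C@@]2(C)[C@H](CB3C4CCCC3CCC4)C(C)=CC[C@@H]2[C@]1(C)CO[Si](C)(C)C(C)(C)C | intermediate
21 | C11 alcohol: 3-acetoxy, 19-OTBS, C7=C8, C9–CH2OH (3S,4R,5S,9R,10R) | CC(=O)O[C@H]1CC[C@@]2(C)[C@H](CO)C(C)=CC[C@@H]2[C@]1(C)CO[Si](C)(C)C(C)(C)C | intermediate
22 | C11 aldehyde: 3-acetoxy, 19-OTBS, C7=C8, C9–CHO (3S,4R,5S,9R,10R) | CC(=O)O[C@H]1CC[C@@]2(C)[C@H](C=O)C(C)=CC[C@@H]2[C@]1(C)CO[Si](C)(C)C(C)(C)C | intermediate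
23 | C9 vinyl compound: 3-acetoxy, 19-OTBS, C7=C8, C11=C12 (3S,4R,5S,9R,10R) | CC(=O)O[C@H]1CC[C@@]2(C)[C@H](C=C)C(C)=CC[C@@H]2[C@]1(C)CO[Si](C)(C)C(C)(C)C | intermediate
24 | tert-butyl acetoacetate, tert-butyl 3-oxobutanoate | CC(=O)CC(=O)OC(C)(C)C | starting material
25 | tert-butyl (E)-3-{[(trifluoromethyl)sulfonyl]oxy}but-2-enoate | C/C(OS(=O)(=O)C(F)(F)F)=C\C(=O)OC(C)(C)C | intermediate
26 | C12 B-alkyl-9-borabicyclo[3.3.1]nonane adduct of 23 (3S,4R,5S,9R,10S) | CC(=O)O[C@H]1CC[C@@]2(C)[C@H](CCB3C4CCCC3CCC4)C(C)=CC[C@@H]2[C@]1(C)CO[Si](C)(C)C(C)(C)C | intermediate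
27 | tert-butyl (E)-5-[(1R,4aS,5R,6S,8aS)-6-acetoxy-5-{[tert-butyl(dimethyl)silyl]oxymethyl}-2,5,8a-trimethyl-1,4,4a,5,6,7,8,8a-octahydronaphthalen-1-yl]-3-methylpent-2-enoate | CC(=O)O[C@H]1CC[C@@]2(C)[C@H](CC/C(C)=C/C(=O)OC(C)(C)C)C(C)=CC[C@@H]2[C@]1(C)CO[Si](C)(C)C(C)(C)C | intermediate
28 | (E)-5-[(1R,4aS,5R,6S,8aS)-6-acetoxy-5-(hydroxymethyl)-2,5,8a-trimethyl-1,4,4a,5,6,7,8,8a-octahydronaphthalen-1-yl]-3-methylpent-2-enoic acid | CC(=O)O[C@H]1CC[C@@]2(C)[C@H](CC/C(C)=C/C(=O)O)C(C)=CC[C@@H]2[C@]1(C)CO | intermediate
29 | (E)-5-[(1R,4aS,5S,6S,8aS)-6-acetoxy-5-formyl-2,5,8a-trimethyl-1,4,4a,5,6,7,8,8a-octahydronaphthalen-1-yl]-3-methylpent-2-enoic acid (3S,4S,5S,9R,10S,13E) | CC(=O)O[C@H]1CC[C@@]2(C)[C@H](CC/C(C)=C/C(=O)O)C(C)=CC[C@@H]2[C@]1(C)C=O | target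

## Step count and least certain steps

Total: 18 steps. Longest linear sequence: 17 steps (1 → 29); step 15 is a one-step side branch.

**Step 6 (key step, proposed new method).** The acyl-anion addition to the hindered β,β-disubstituted nitroalkene may be slow. Aldol self-condensation of the aldehyde, crossed benzoin closure onto the C9 ketone, or base-induced deconjugation of the nitroalkene could then take over. Facial selectivity at C4 may also be poor, since the substrate bias is modest.

**Step 4.** Regiocontrol in the elimination could be lost, giving the deconjugated allylic nitro isomer, or conversion at the hindered alkene could be low. The fallback replaces the nitroxide-mediated one-pot process by a two-stage addition–elimination. It sets out from 9 and returns at 10: iodonitration with I2 and AgNO2 in Et2O gives the β-iodo nitro adduct F1, and Et3N then removes HI through the nitronate.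

**Step 7.** The reduction could stall at the hindered oxime, or the β-keto aldehyde could be cleaved (deformylation) during the aqueous stage. The fallback changes from reductive to oxidative, anhydrous cleavage. It sets out from 13 and returns at 14: the nitronate is treated with dimethyldioxirane in acetone at 0 °C. No new compound arises on this detour (entry F0).

**Step 8.** The internal hydride transfer from the axial C19 arm needs a boat-like array and may be too slow, so the reduction would stop after the aldehyde. The fallback gives up the directed reduction and removes the enone first. It sets out from 15 and returns at 18.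
- Ketalization of the saturated C3 ketone (1,2-bis(trimethylsilyloxy)ethane, catalytic TMSOTf, −78 °C) gives the dioxolane F2.
- Wittig methylenation at C9 gives the diene F3.
- Mild acid (pyridinium p-toluenesulfonate, wet acetone) frees the hydroxy ketone F4.
- LiBH(s-Bu)3 at −78 °C, now with no enone to attack, gives the axial alcohol as diol F5.
- Selective silylation of the primary hydroxyl as in step 9 gives 18.

**Step 10.** Addition of the bulky ylide to the ketone beside the quaternary C10 may be slow, and the basic ylide could instead deprotonate the enone at C6. The fallback replaces the ylide by a small, less basic nucleophile in an addition–elimination sequence. It sets out from 17 and returns at 18: Me3SiCH2Li with CeCl3 adds to C9 to give the β-hydroxysilane F6, and KH in THF then effects the Peterson elimination.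

**Step 14 (with the handling of 22 from step 13).** The β,γ-unsaturated aldehyde could enolize, which would move the alkene into conjugation or epimerize C9. The fallback avoids the aldehyde. It sets out from 21 and returns at 23: Appel iodination gives the iodide F7, zinc insertion (activated Zn, THF/DMA) gives the alkylzinc iodide F8, and Negishi coupling with vinyl bromide (Pd(PPh3)4) gives 23. The acetate tolerates the organozinc.

## Further compounds

F1 | step 4 | 6-(3-hydroxypropyl)-5-(2-iodo-1-nitropropan-2-yl)-2,6-dimethylcyclohex-2-en-1-one (ring centres as in 9; epimers at the iodo carbon) | OCCC[C@@]1(C)C(=O)C(C)=CC[C@@H]1C(C)(I)C[N+](=O)[O-]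
F0 | step 7 | none | none
F2 | step 8 | 3,3-ethylenedioxy ketal of 15 | O1CCOC12CC[C@@]3(C)C(=O)C(C)=CC[C@@H]3[C@]2(C)CO
F3 | step 8 | 9-methylidene derivative of F2 | O1CCOC12CC[C@@]3(C)C(=C)C(C)=CC[C@@H]3[C@]2(C)CO
F4 | step 8 | 19-hydroxy-9-methylidene 3-ketone | O=C1CC[C@@]2(C)C(=C)C(C)=CC[C@@H]2[C@]1(C)CO
F5 | step 8 | 9-methylidene 3,19-diol (C3 hydroxyl axial) | O[C@H]1CC[C@@]2(C)C(=C)C(C)=CC[C@@H]2[C@]1(C)CO
F6 | step 10 | C9 tertiary alcohol bearing a trimethylsilylmethyl group, from 17 (C9 epimers) | O[C@H]1CC[C@@]2(C)C(O)(C[Si](C)(C)C)C(C)=CC[C@@H]2[C@]1(C)CO[Si](C)(C)C(C)(C)C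
F7 | step 14 | C11 iodide: 3-acetoxy, 19-OTBS, C7=C8, C9–CH2I | CC(=O)O[C@H]1CC[C@@]2(C)[C@H](CI)C(C)=CC[C@@H]2[C@]1(C)CO[Si](C)(C)C(C)(C)C
F8 | step 14 | C11 alkylzinc iodide from F7 | CC(=O)O[C@H]1CC[C@@]2(C)[C@H](C[Zn]I)C(C)=CC[C@@H]2[C@]1(C)CO[Si](C)(C)C(C)(C)C
A1 | alternative 1 | cyclopropyl carbinol (C8–C9–C11 cyclopropane, C7 hydroxyl, 3-acetoxy, 19-OTBS) | CC(=O)O[C@H]1CC[C@@]2(C)[C@@H]3C[C@]3(C)[C@H](O)C[C@@H]2[C@]1(C)CO[Si](C)(C)C(C)(C)C
A2 | alternative 1 | allylic alcohol with C8=C9 and C7 hydroxyl | CC(=O)O[C@H]1CC[C@@]2(C)C=C(C)[C@H](O)C[C@@H]2[C@]1(C)CO[Si](C)(C)C(C)(C)C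
A3 | alternative 2 | ring A aldehyde ester (cycloadduct) | C[Si](C)(C(C)(C)C)OC1=CC[C@@](C)(C=O)[C@H](CC2(CC)OCCO2)[C@H]1C(=O)OC
A4 | alternative 2 | methyl (Z)-3-{[tert-butyl(dimethyl)silyl]oxy}penta-2,4-dienoate | C=C/C(O[Si](C)(C)C(C)(C)C)=C/C(=O)OC
A5 | alternative 2 | (E)-4-(2-ethyl-1,3-dioxolan-2-yl)-2-methylbut-2-enal | O=C/C(C)=C/CC1(CC)OCCO1
A6 | alternative 3 | bicyclic dienone ester with C9 vinyl cis to C10 methyl | O=C1C=C[C@@]2(C)[C@H](C=C)C(C)=CCC2=C1C(=O)OC
A7 | alternative 3 | methyl 2-hydroxy-5-methyl-6-[(2Z,4E)-6-(methoxycarbonyloxy)-3-methylhexa-2,4-dien-1-yl]benzoate | COC(=O)c1c(O)ccc(C)c1C/C=C(C)\C=C\COC(=O)OC
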